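**Plan**

- The target is an achiral 2-aryl-1-benzofuran-3-carbaldehyde. In its benzo ring the bonds C3a–C4 and C7–C7a enclose the four-carbon unit C4–C5–C6–C7, with oxygen on C7 and the hydroxypropyl chain on C5. This is the pattern of a 3-alkyl vinylketene acetal, and C3a=C7a is a furan double bond that a nitro group on C7a turns into a dienophile.
- Retrosynthesis: CHO goes back to CO2Me and 7-OMe to 7-OH; then C3a–C4 and C7–C7a are cut together, giving a 5-nitrofuran-3-carboxylate and a 1,1-bis(silyloxy)diene. The furan is cut at C3–C4 and O1–C5 (Feist–Benary), the diene precursor at the C2=C3 bond of an enoic acid (Horner–Wadsworth–Emmons).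
- Forward: the furan ring is made first and nitrated (steps 1–4), the diene is assembled in parallel (steps 5–8), the benzo ring is closed last by cycloaddition and double elimination (step 9), and methylation, hydride reduction and MnO2 oxidation finish the route (steps 10–12).
- Stereochemistry: the target has no stereocentre. The only stereo-element on the way, the E geometry of the enoic acid, steers dienolate formation to the methyl group and vanishes in the diene.

Key step: step 9

Remark: the aryl phenol is carried as a pivalate (inert to K2CO3/MeI, cleaved by LiAlH4), and both silyl ethers are shed in the acid work-up of step 9, since neither the methylation nor the MnO2 oxidation touches a saturated primary alcohol.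

**Route**

Step 1
Reactants: 1 acetovanillone
Product: 2 methyl 3-(4-hydroxy-3-methoxyphenyl)-3-oxopropanoate
Conditions: NaH (3.5 equiv), (MeO)2CO (4 equiv), THF, reflux; then 1 M aq. HCl
Reagents that add atoms: dimethyl carbonate, COC(=O)OC
Why: Crossed Claisen condensation in which the ketone enolate (formed beside the phenoxide) is C-acylated by dimethyl carbonate and the equilibrium is pulled over by deprotonation of the β-keto ester, any aryl carbonate formed at the phenoxide being cleaved again by the methoxide set free.

Step 2
Reactants: 2 methyl 3-(4-hydroxy-3-methoxyphenyl)-3-oxopropanoate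
Product: 3 methyl 3-[3-methoxy-4-(pivaloyloxy)phenyl]-3-oxopropanoate
Conditions: PivCl (1.05 equiv), pyridine, CH2Cl2, 0 °C
Reagents that add atoms: pivaloyl chloride, CC(C)(C)C(=O)Cl
Why: Chemoselective O-acylation of the phenol, which under pyridine is far more nucleophilic than the un-ionised β-keto ester, installs a hindered, electron-withdrawing ester that survives acid, nitration and carbonate base and is removed by hydride in step 11.

Step 3
Reactants: 3 methyl 3-[3-methoxy-4-(pivaloyloxy)phenyl]-3-oxopropanoate; 4 chloroacetaldehyde (about 50 % in water)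
Product: 6 methyl 2-[3-methoxy-4-(pivaloyloxy)phenyl]furan-3-carboxylate, via hydroxydihydrofuran ester 5 (not isolated)
Conditions: pyridine, 50 °C; then 2 M aq. HCl, THF, rt
Reagents that add atoms: none
Why: Feist–Benary furan synthesis, in which aldol addition of the active methylene to the aldehyde, 5-exo-tet displacement of chloride by the enol oxygen and acid-promoted dehydration of hydroxydihydrofuran 5 give the 2-aryl-3-carboxylate furan with C4 and C5 free.

Step 4
Reactants: 6 methyl 2-[3-methoxy-4-(pivaloyloxy)phenyl]furan-3-carboxylate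
Product: 8 methyl 2-[3-methoxy-4-(pivaloyloxy)phenyl]-5-nitrofuran-3-carboxylate, via acetoxy nitro dihydrofuran 7 (not isolated)
Conditions: fuming HNO3 (1.05 equiv), Ac2O, −15 °C; then pyridine, 0 °C to rt
Reagents that add atoms: nitric acid, O[N+](=O)[O-]
Why: Electrophilic nitration by acetyl nitrate at the only free α-position of the furan (C5), by far the most nucleophilic carbon in 6, proceeds through the 2,5-adduct 7, from which pyridine removes acetic acid to restore the furan, while the ester keeps C4 and the pivalate keeps the aryl ring from competing.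

Step 5
Reactants: 9 5-hydroxypentan-2-one
Product: 10 5-[(tert-butyldimethylsilyl)oxy]pentan-2-one
Conditions: TBSCl, imidazole, CH2Cl2, 0 °C to rt
Reagents that add atoms: tert-butyldimethylsilyl chloride, CC(C)(C)[Si](C)(C)Cl
Why: Standard imidazole-mediated silylation of a primary alcohol, which also locks the hydroxy ketone in its open-chain form for the olefination.

Step 6
Reactants: 10 5-[(tert-butyldimethylsilyl)oxy]pentan-2-one; 11 triethyl phosphonoacetate
Product: 12 ethyl (2E)-6-[(tert-butyldimethylsilyl)oxy]-3-methylhex-2-enoate
Conditions: NaH, THF, 0 °C to reflux; silica chromatography to remove the minor Z isomer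
Reagents that add atoms: none
Why: Horner–Wadsworth–Emmons olefination of the methyl ketone with the sodium phosphonate anion, expected to favour the E alkene (chain anti to the ester), which is separated from the Z isomer because the alkene geometry decides the site of deprotonation in step 8.

Step 7
Reactants: 12 ethyl (2E)-6-[(tert-butyldimethylsilyl)oxy]-3-methylhex-2-enoate
Product: 13 (2E)-6-[(tert-butyldimethylsilyl)oxy]-3-methylhex-2-enoic acid
Conditions: LiOH, THF/MeOH/H2O, 40 °C; then 1 M aq. HCl to pH 4, 0 °C
Reagents that add atoms: lithium hydroxide, [Li+].[OH-]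
Why: Saponification of the ethyl ester with LiOH, to which the primary TBS ether and the alkene geometry are inert, followed by mild acidification that spares the silyl ether.

Step 8
Reactants: 13 (2E)-6-[(tert-butyldimethylsilyl)oxy]-3-methylhex-2-enoic acid
Product: 15 1,1-bis(trimethylsilyloxy)-3-{3-[(tert-butyldimethylsilyl)oxy]propyl}buta-1,3-diene, via dilithium dienediolate 14 (not isolated)
Conditions: LiN(iPr)2 (2.2 equiv), THF, −78 to 0 °C; TMSCl (2.5 equiv), −78 °C to rt; pentane, filtration under argon, used crude
Reagents that add atoms: chlorotrimethylsilane, C[Si](C)(C)Cl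
Why: Double deprotonation gives the carboxylate-derived dienediolate 14, the second base equivalent removing a proton from the C3 methyl group that lies syn to the carboxylate in the E acid, and the hard oxygen centres are then silylated to the bis(silyl) vinylketene acetal (ketene silyl acetal formation from a carboxylic acid dianion).

Step 9
Reactants: 8 methyl 2-[3-methoxy-4-(pivaloyloxy)phenyl]-5-nitrofuran-3-carboxylate; 15 1,1-bis(trimethylsilyloxy)-3-{3-[(tert-butyldimethylsilyl)oxy]propyl}buta-1,3-diene (3 equiv)
Product: 19 methyl 7-hydroxy-5-(3-hydroxypropyl)-2-[3-methoxy-4-(pivaloyloxy)phenyl]-1-benzofuran-3-carboxylate, via nitro cycloadduct 16 (not isolated), via bis(silyloxy) dihydrobenzofuran 17 (not isolated), via silylated benzofuran 18 (not isolated)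
Conditions: toluene, sealed tube, 110 °C; evaporate; then 1 M aq. HCl, THF, rt
Reagents that add atoms: none
Why: The nitro group makes the furan C4=C5 bond of 8 a polarised, electron-poor alkene, and the electron-rich ketene acetal diene 15 adds across it in a polar, normal-electron-demand Diels–Alder reaction (concerted but strongly asynchronous, or stepwise through a nitronate/silyloxycarbenium zwitterion), its CH2 terminus bonding to the carbon β to nitro (the future C3a–C4 bond) and its acetal carbon to the nitro-bearing carbon (the future C7–C7a bond). The closest known reaction type is the thermal cycloaddition of 2-nitrofurans, 5-nitrofuran-3-carboxylates included, with 1-alkoxy-3-silyloxybutadienes, which gives hydroxybenzofurans after loss of nitrous acid. The six-membered benzo ring is thus closed by an intermolecular [4+2] cycloaddition that is suprafacial on both partners. The two transient stereocentres of 16 (C3a and C7a, cis by suprafacial addition) are erased when nitrous acid is eliminated to restore the furan in 17, 1,4-elimination of trimethylsilanol from the ketal carbon then aromatises the new ring to 18, and dilute acid hydrolyses both silyl ethers to 19. The selectivity needed is regiochemical and positional: the largest HOMO coefficient of 15 lies on its unsubstituted CH2 terminus and the largest LUMO coefficient of 8 on the carbon β to nitro, which places the oxygen on C7 and the chain on C5, while the C2=C3 bond is tetrasubstituted, donor-substituted and far less electrophilic than the nitroalkene. The excess of 15 absorbs the nitrous acid set free, and the new phenol stays silylated until the volatiles are removed, so it is not exposed to nitrosating species.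

Step 10
Reactants: 19 methyl 7-hydroxy-5-(3-hydroxypropyl)-2-[3-methoxy-4-(pivaloyloxy)phenyl]-1-benzofuran-3-carboxylate
Product: 20 methyl 5-(3-hydroxypropyl)-7-methoxy-2-[3-methoxy-4-(pivaloyloxy)phenyl]-1-benzofuran-3-carboxylate
Conditions: MeI, K2CO3, acetone, rt
Reagents that add atoms: iodomethane, CI
Why: Williamson ether synthesis in which K2CO3 ionises only the phenol, so the primary alcohol stays unmethylated and the hindered aryl pivalate and the methyl ester are not touched.

Step 11
Reactants: 20 methyl 5-(3-hydroxypropyl)-7-methoxy-2-[3-methoxy-4-(pivaloyloxy)phenyl]-1-benzofuran-3-carboxylate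
Product: 21 4-[3-(hydroxymethyl)-5-(3-hydroxypropyl)-7-methoxy-1-benzofuran-2-yl]-2-methoxyphenol
Conditions: LiAlH4 (4 equiv), THF, 0 °C; aq. potassium sodium tartrate work-up
Reagents that add atoms: none
Why: LiAlH4 reduces the methyl ester to the primary alcohol and at the same time cleaves the aryl pivalate reductively, and the neutral tartrate work-up avoids acid, to which the electron-rich benzofuranylmethanol is sensitive.

Step 12
Reactants: 21 4-[3-(hydroxymethyl)-5-(3-hydroxypropyl)-7-methoxy-1-benzofuran-2-yl]-2-methoxyphenol
Product: 22 2-(4-hydroxy-3-methoxyphenyl)-5-(3-hydroxypropyl)-7-methoxy-1-benzofuran-3-carbaldehyde (target)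
Conditions: activated MnO2 (15 equiv), acetone, rt
Reagents that add atoms: none
Why: Chemoselective MnO2 oxidation of the benzylic-type benzofuran-3-ylmethanol to the aldehyde, a reagent that leaves saturated primary alcohols and guaiacyl phenols alone (as in the oxidation of coniferyl alcohol to coniferaldehyde) and cannot over-oxidise.

**Compound list**

1 | acetovanillone, 1-(4-hydroxy-3-methoxyphenyl)ethan-1-one | CC(=O)c1ccc(O)c(OC)c1 | starting material
2 | methyl 3-(4-hydroxy-3-methoxyphenyl)-3-oxopropanoate | COC(=O)CC(=O)c1ccc(O)c(OC)c1 | intermediate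
3 | methyl 3-[3-methoxy-4-(pivaloyloxy)phenyl]-3-oxopropanoate | COC(=O)CC(=O)c1ccc(OC(=O)C(C)(C)C)c(OC)c1 | intermediate
4 | chloroacetaldehyde | ClCC=O | starting material
5 | methyl 4-hydroxy-2-[3-methoxy-4-(pivaloyloxy)phenyl]-4,5-dihydrofuran-3-carboxylate (racemic, not isolated) | COC(=O)C1=C(c2ccc(OC(=O)C(C)(C)C)c(OC)c2)OCC1O | intermediate
6 | methyl 2-[3-methoxy-4-(pivaloyloxy)phenyl]furan-3-carboxylate | COC(=O)c1ccoc1-c1ccc(OC(=O)C(C)(C)C)c(OC)c1 | intermediate
7 | methyl 2-acetoxy-2-[3-methoxy-4-(pivaloyloxy)phenyl]-5-nitro-2,5-dihydrofuran-3-carboxylate (diastereomer mixture, not isolated) | COC(=O)C1=CC([N+](=O)[O-])OC1(OC(C)=O)c1ccc(OC(=O)C(C)(C)C)c(OC)c1 | intermediate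
8 | methyl 2-[3-methoxy-4-(pivaloyloxy)phenyl]-5-nitrofuran-3-carboxylate | COC(=O)c1cc([N+](=O)[O-])oc1-c1ccc(OC(=O)C(C)(C)C)c(OC)c1 | intermediate
9 | 5-hydroxypentan-2-one | CC(=O)CCCO | starting material
10 | 5-[(tert-butyldimethylsilyl)oxy]pentan-2-one | CC(=O)CCCO[Si](C)(C)C(C)(C)C | intermediate
11 | triethyl phosphonoacetate | CCOC(=O)CP(=O)(OCC)OCC | starting material
12 | ethyl (2E)-6-[(tert-butyldimethylsilyl)oxy]-3-methylhex-2-enoate | CCOC(=O)/C=C(\C)CCCO[Si](C)(C)C(C)(C)C | intermediate
13 | (2E)-6-[(tert-butyldimethylsilyl)oxy]-3-methylhex-2-enoic acid | OC(=O)/C=C(\C)CCCO[Si](C)(C)C(C)(C)C | intermediate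
14 | dilithium 6-[(tert-butyldimethylsilyl)oxy]-3-methylidenehex-1-ene-1,1-bis(olate) (not isolated) | C=C(CCCO[Si](C)(C)C(C)(C)C)C=C([O-])[O-].[Li+].[Li+] | intermediate
15 | 1,1-bis(trimethylsilyloxy)-3-{3-[(tert-butyldimethylsilyl)oxy]propyl}buta-1,3-diene | C=C(CCCO[Si](C)(C)C(C)(C)C)C=C(O[Si](C)(C)C)O[Si](C)(C)C | intermediate
16 | methyl cis-5-{3-[(tert-butyldimethylsilyl)oxy]propyl}-2-[3-methoxy-4-(pivaloyloxy)phenyl]-7a-nitro-7,7-bis(trimethylsilyloxy)-3a,4,7,7a-tetrahydro-1-benzofuran-3-carboxylate (H-3a and 7a-NO2 on the same face; racemic, one enantiomer drawn; not isolated) | COC(=O)C1=C(c2ccc(OC(=O)C(C)(C)C)c(OC)c2)O[C@@]2([N+](=O)[O-])[C@@H]1CC(CCCO[Si](C)(C)C(C)(C)C)=CC2(O[Si](C)(C)C)O[Si](C)(C)C | intermediate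
17 | methyl 5-{3-[(tert-butyldimethylsilyl)oxy]propyl}-2-[3-methoxy-4-(pivaloyloxy)phenyl]-7,7-bis(trimethylsilyloxy)-4,7-dihydro-1-benzofuran-3-carboxylate (not isolated) | COC(=O)c1c(-c2ccc(OC(=O)C(C)(C)C)c(OC)c2)oc2c1CC(CCCO[Si](C)(C)C(C)(C)C)=CC2(O[Si](C)(C)C)O[Si](C)(C)C | intermediate
18 | methyl 5-{3-[(tert-butyldimethylsilyl)oxy]propyl}-2-[3-methoxy-4-(pivaloyloxy)phenyl]-7-(trimethylsilyloxy)-1-benzofuran-3-carboxylate (not isolated) | COC(=O)c1c(-c2ccc(OC(=O)C(C)(C)C)c(OC)c2)oc2c(O[Si](C)(C)C)cc(CCCO[Si](C)(C)C(C)(C)C)cc12 | intermediate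
19 | methyl 7-hydroxy-5-(3-hydroxypropyl)-2-[3-methoxy-4-(pivaloyloxy)phenyl]-1-benzofuran-3-carboxylate | COC(=O)c1c(-c2ccc(OC(=O)C(C)(C)C)c(OC)c2)oc2c(O)cc(CCCO)cc12 | intermediate
20 | methyl 5-(3-hydroxypropyl)-7-methoxy-2-[3-methoxy-4-(pivaloyloxy)phenyl]-1-benzofuran-3-carboxylate | COC(=O)c1c(-c2ccc(OC(=O)C(C)(C)C)c(OC)c2)oc2c(OC)cc(CCCO)cc12 | intermediate
21 | 4-[3-(hydroxymethyl)-5-(3-hydroxypropyl)-7-methoxy-1-benzofuran-2-yl]-2-methoxyphenol | COc1cc(-c2oc3c(OC)cc(CCCO)cc3c2CO)ccc1O | intermediate
22 | 2-(4-hydroxy-3-methoxyphenyl)-5-(3-hydroxypropyl)-7-methoxy-1-benzofuran-3-carbaldehyde | COc1cc(-c2oc3c(OC)cc(CCCO)cc3c2C=O)ccc1O | target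

**Step count**

Total step count: 12. Longest linear sequence: 8 steps (steps 1–4 then 9–12; the diene branch, steps 5–8 then 9–12, is equally long).

**Steps most likely to fail**

First, step 9. The cycloaddition at the trisubstituted, 2-aryl-bearing nitrofuran may be so slow that protodesilylation of the diene by the nitrous acid set free, or Michael addition of the ketene acetal without ring closure, outruns the annulation. The fallback gives up the cycloaddition and builds the furan ring onto a ready-made benzene ring; it sets out from β-keto ester 3. Commercial 4-(3-hydroxypropyl)-2-methoxyphenol is acetylated at the aliphatic hydroxyl only (vinyl acetate, Candida antarctica lipase B) to give 3-(4-hydroxy-3-methoxyphenyl)propyl acetate F1. Compound 3 and F1 are then joined by the FeCl3·6H2O-catalysed oxidative coupling–annulation of phenols with β-keto esters (di-tert-butyl peroxide, 1,2-dichloroethane, 100 °C). The free ortho position of the phenol couples with the α-carbon of 3 and the phenol oxygen condenses with the ketone, giving methyl 5-(3-acetoxypropyl)-7-methoxy-2-[3-methoxy-4-(pivaloyloxy)phenyl]-1-benzofuran-3-carboxylate F2. LiAlH4 under the conditions of step 11 reduces the methyl ester and removes acetate and pivalate, and the route is rejoined at triol 21.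

Second, step 8. Deprotonation may occur in part at the chain methylene instead of the methyl group, the second deprotonation of the carboxylate may stay incomplete, or silylation may take place on carbon, so that a regioisomeric or impure diene results. The fallback sets out from ketone 10 and makes the dienolate by an α-deprotonation that has no regiochemical alternative. Kinetic enolisation at the methyl group (LiN(iPr)2, THF, −78 °C) and trapping with PhNTf2 should give 5-[(tert-butyldimethylsilyl)oxy]pent-1-en-2-yl trifluoromethanesulfonate F3. Negishi coupling with the Reformatsky reagent BrZnCH2CO2Et under Pd(PPh3)4 in THF should give ethyl 6-[(tert-butyldimethylsilyl)oxy]-3-methylidenehexanoate F4. Hydrolysis with LiOH in THF/H2O at 0 °C, kept cold to avoid migration of the double bond into conjugation, should give 6-[(tert-butyldimethylsilyl)oxy]-3-methylidenehexanoic acid F5. Treatment of F5 with LiN(iPr)2 (2.2 equiv) and TMSCl as in step 8 removes the doubly activated α-proton, passes through the same dienediolate 14 and rejoins the route at diene 15.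

Third, step 4. Nitration of the guaiacyl ring or oxidative opening of the furan may compete with substitution at C5. The fallback sets out from furan 6 and avoids any electrophilic nitrating agent. Iodination with N-iodosuccinimide (MeCN, rt) at the free α-position should give methyl 5-iodo-2-[3-methoxy-4-(pivaloyloxy)phenyl]furan-3-carboxylate F6. An Ullmann-type nitro-deiodination (Cu powder, N,N'-dimethylethylenediamine, tetrabutylammonium nitrite, DMF, 90 °C) then delivers nitrofuran 8, where the route is rejoined.

**Further compounds**

F1 | step 9 | 3-(4-hydroxy-3-methoxyphenyl)propyl acetate | CC(=O)OCCCc1ccc(O)c(OC)c1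
F2 | step 9 | methyl 5-(3-acetoxypropyl)-7-methoxy-2-[3-methoxy-4-(pivaloyloxy)phenyl]-1-benzofuran-3-carboxylate | COC(=O)c1c(-c2ccc(OC(=O)C(C)(C)C)c(OC)c2)oc2c(OC)cc(CCCOC(C)=O)cc12
F3 | step 8 | 5-[(tert-butyldimethylsilyl)oxy]pent-1-en-2-yl trifluoromethanesulfonate | C=C(CCCO[Si](C)(C)C(C)(C)C)OS(=O)(=O)C(F)(F)F
F4 | step 8 | ethyl 6-[(tert-butyldimethylsilyl)oxy]-3-methylidenehexanoate | CCOC(=O)CC(=C)CCCO[Si](C)(C)C(C)(C)C
F5 | step 8 | 6-[(tert-butyldimethylsilyl)oxy]-3-methylidenehexanoic acid | OC(=O)CC(=C)CCCO[Si](C)(C)C(C)(C)C
F6 | step 4 | methyl 5-iodo-2-[3-methoxy-4-(pivaloyloxy)phenyl]furan-3-carboxylate | COC(=O)c1cc(I)oc1-c1ccc(OC(=O)C(C)(C)C)c(OC)c1
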